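Watch what J costs. X reacts with L to give G and with J to give E and Z; E slowly becomes D, and Z can hold a further J as Q. Amounts below are fractions of the X charged.

| setting | grey | blue | Friday's | Wednesday's |
|---|---|---|---|---|
| X | 45 mM | 45 mM | 45 mM | 45 mM |
| J | 49.5 mM | 49.5 mM | 50.0 mM | 99.0 mM |
| L | 6 mM | 18 mM | 9.00 mM | 9.00 mM |
| remark | run made earlier | run made earlier |  |  |
| time |  |  | 25 h | 25 h |

| run | time / h | X / % | E / % |
|---|---|---|---|
| grey | 1.00 | 76.9 | 9.2 |
| grey | 2.00 | 70.5 | 15.5 |
| grey | 3.00 | 64.1 | 19.9 |
| grey | 4.00 | 59.5 | 22.7 |
| grey | 5.00 | 56.2 | 25.9 |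
| blue | 0.417 | 61.6 | 3.7 |
| blue | 1.33 | 51.0 | 8.9 |
| blue | 2.50 | 44.9 | 13.5 |
| blue | 4.00 | 38.7 | 17.5 |
| blue | 5.00 | 36.2 | 19.1 |

(each reading ± 0.3 percentage points)

- part of the X that has reacted at the end, Friday's
- part of the X that has reacted at the end, Wednesday's
- what raising the concentration of J from its lowest to its highest value here does to the part of the X that has reacted (changes below 5 percentage points count as none) (it falls / it rises / no change)

The grey run looks odd. It charges J at 1.10, an excess, so you might expect the loss of X to follow X. Yet from the window 1.00 h to 3.00 h to the window 3.00 h to 5.00 h that loss slows by a factor of 1.62, while X, taken as the mean of each window's ends, falls by a factor of 1.17.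

Take the rate as a constant times X times J. Then J must have fallen by a factor of 1.38. L is out of the reckoning by then: at the first grey reading, X lost beyond E is 13.9%, against an L charge of 13.3%. Subtracting that from the X lost gives the X converted by J at each window's middle, 0.162 and 0.265. My reckoning then gives 2.05 for the J cost, the J lost per X converted by J. Replacing the means by the readings at mid-window gives 1.93, so the cost read from these scattered readings is about two: one J reacts, and one is held in Q.

On Friday's, J at that cost reaches 54.1% of X, less than the 80.0% left after L. J is thus the limiting reagent on Friday's, and my ceiling, an estimate that stands only while Q holds its J, is 74.1%. On Wednesday's, J reaches 107%, more than that, so the J cost sets no such ceiling.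

The forecast says 73% for Friday's and 96% for Wednesday's, and of raising J, it rises; its ground is that “each X converted uses two J, meaning Z binds J tightly as Q”.

The flasks give 70.8% on Friday's and 95.7% on Wednesday's, and with J raised, it rises, by 25 percentage points.

    X + L → G (k = 140 M⁻¹ h⁻¹)
    X + J → Z + E (k = 2.60 M⁻¹ h⁻¹)
    E ⇌ D (K = 0.550, k = 0.0850 h⁻¹)
    J + Z ⇌ Q, settled at all times (K = 19000 M⁻¹)

Wednesday's end shows 2.00 J lost per X converted by J. For a neighbouring flask, Wednesday's with 40 mM of J, the ceiling reckons to 63.3%, and that flask stands at 62.0% reacted at the end. The half-life of X against L, with L held at its charge, is 0.55 h, shorter than the 5.3 h against J as charged on Friday's. At Friday's end, L stands at 0% of its charge and G at 20.0%.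

All runs are simulated from invented constants, noise included.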